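**Assumption:** the target has no stereocentre (it is achiral), so no enantiocontrol is needed; 2,6-dichloro-3-hydroxybenzaldehyde, 4-(benzyloxy)benzyl chloride and 3-bromo-5-methoxyphenol are taken as catalogue compounds (availability not checked).

**Retrosynthetic overview**
1. Target 9 ⇐ one global hydrogenation of stilbene 8 (C=C saturation plus removal of three O-benzyl groups).
2. 8 ⇐ Heck coupling of the 2,6-dibenzylstyrene 6 with 3-bromo-5-methoxyphenol 7 (ring A–bridge bond).
3. 6 ⇐ double Negishi benzylation of dichlorostyrene 3 with 4-(benzyloxy)benzylzinc chloride (both ArCH2–Ar bonds at once).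
4. 3 ⇐ O-benzylation and Wittig methylenation of 2,6-dichloro-3-hydroxybenzaldehyde 1, which already carries the full 1,2,3,4-substitution pattern.
5. No ring is formed: all four benzene rings are bought. They are joined in the order central ring → two p-oxybenzyl rings → ring A.

**Route**

Step 1
Reactants: 1 2,6-dichloro-3-hydroxybenzaldehyde
Product: 2 3-(benzyloxy)-2,6-dichlorobenzaldehyde
Conditions: BnBr, K2CO3, DMF, rt
Reagents that add atoms: benzyl bromide, BrCc1ccccc1
Why: Williamson ether synthesis on the acidic phenol masks it as a benzyl ether that survives ylide, organozinc and Pd chemistry and is removed in the final hydrogenation.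

Step 2
Reactants: 2 3-(benzyloxy)-2,6-dichlorobenzaldehyde
Product: 3 1-(benzyloxy)-2,4-dichloro-3-ethenylbenzene
Conditions: Ph3PCH3Br, KOtBu, THF, 0 °C to rt
Reagents that add atoms: methyltriphenylphosphonium bromide, C[P+](c1ccccc1)(c1ccccc1)c1ccccc1.[Br-]
Why: Wittig methylenation of a non-enolisable, electron-poor aldehyde proceeds cleanly despite the two ortho chlorines and removes the carbonyl that a benzylzinc reagent would attack.

Step 3
Reactants: 3 1-(benzyloxy)-2,4-dichloro-3-ethenylbenzene; 4 4-(benzyloxy)benzyl chloride (3 equiv)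
Product: 6 1-(benzyloxy)-2,4-bis[4-(benzyloxy)benzyl]-3-ethenylbenzene, via 4-(benzyloxy)benzylzinc chloride 5 (not isolated)
Conditions: 4, Zn dust, LiCl, THF, 25 °C; then 3, Pd(OAc)2 (5 mol%), SPhos (10 mol%), THF, 65 °C
Reagents that add atoms: zinc, [Zn] (retained only in intermediate 5)
Why: LiCl-mediated zinc insertion gives the benzylic zinc chloride without Wurtz coupling, and a double Negishi sp2–sp3 cross-coupling with a bulky biarylphosphine Pd catalyst replaces both hindered aryl chlorides while the vinyl group and benzyl ethers are untouched.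

Step 4
Reactants: 6 1-(benzyloxy)-2,4-bis[4-(benzyloxy)benzyl]-3-ethenylbenzene; 7 3-bromo-5-methoxyphenol
Product: 8 3-[(E)-2-{3-(benzyloxy)-2,6-bis[4-(benzyloxy)benzyl]phenyl}ethenyl]-5-methoxyphenol
Conditions: Pd(OAc)2, P(o-tol)3, NaOAc, DMA, 120 °C
Reagents that add atoms: none
Why: Mizoroki–Heck arylation goes at the unhindered terminal vinyl carbon to give the E-stilbene, the meta-oxygenated aryl bromide is not deactivated toward oxidative addition, and the free phenol is tolerated (alkene geometry is irrelevant because it is hydrogenated next).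

Step 5
Reactants: 8 3-[(E)-2-{3-(benzyloxy)-2,6-bis[4-(benzyloxy)benzyl]phenyl}ethenyl]-5-methoxyphenol
Product: 9 2,4-bis(4-hydroxybenzyl)-3-[2-(3-hydroxy-5-methoxyphenyl)ethyl]phenol (target)
Conditions: H2 (1–3 atm), 10% Pd/C, EtOAc/MeOH, rt
Reagents that add atoms: none
Why: Catalytic hydrogenation saturates the stilbene and hydrogenolyses the three aryl benzyl ethers in one operation, while the aryl methyl ether and the diarylmethane C–C bonds are inert; no stereocentre is created.

**Compound list**
1 | 2,6-dichloro-3-hydroxybenzaldehyde | O=Cc1c(Cl)ccc(O)c1Cl | starting material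
2 | 3-(benzyloxy)-2,6-dichlorobenzaldehyde | O=Cc1c(Cl)ccc(OCc2ccccc2)c1Cl | intermediate
3 | 1-(benzyloxy)-2,4-dichloro-3-ethenylbenzene | C=Cc1c(Cl)ccc(OCc2ccccc2)c1Cl | intermediate
4 | 4-(benzyloxy)benzyl chloride | ClCc1ccc(OCc2ccccc2)cc1 | starting material
5 | 4-(benzyloxy)benzylzinc chloride | Cl[Zn]Cc1ccc(OCc2ccccc2)cc1 | intermediate
6 | 1-(benzyloxy)-2,4-bis[4-(benzyloxy)benzyl]-3-ethenylbenzene | C=Cc1c(Cc2ccc(OCc3ccccc3)cc2)ccc(OCc2ccccc2)c1Cc1ccc(OCc2ccccc2)cc1 | intermediate
7 | 3-bromo-5-methoxyphenol | COc1cc(O)cc(Br)c1 | starting material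
8 | 3-[(E)-2-{3-(benzyloxy)-2,6-bis[4-(benzyloxy)benzyl]phenyl}ethenyl]-5-methoxyphenol | COc1cc(O)cc(/C=C/c2c(Cc3ccc(OCc4ccccc4)cc3)ccc(OCc3ccccc3)c2Cc2ccc(OCc3ccccc3)cc2)c1 | intermediate
9 | 2,4-bis(4-hydroxybenzyl)-3-[2-(3-hydroxy-5-methoxyphenyl)ethyl]phenol | COc1cc(O)cc(CCc2c(Cc3ccc(O)cc3)ccc(O)c2Cc2ccc(O)cc2)c1 | target

**Total step count:** 5. **Longest linear sequence:** 5 (1 → 2 → 3 → 6 → 8 → 9).

**Three steps most likely to fail, with fallbacks**

Step 3 (double Negishi coupling on two ortho-flanked aryl chlorides; risk of stopping at mono-coupling or of benzylzinc homocoupling). The fallback reverses the polarity of the coupling. It sets out from 3, which is converted by Miyaura borylation (B2pin2, KOAc, XPhos-Pd-G2, dioxane, 100 °C) into the bis-boronate 2,2'-[4-(benzyloxy)-2-ethenyl-1,3-phenylene]bis(4,4,5,5-tetramethyl-1,3,2-dioxaborolane) F1. F1 is then joined to two equivalents of benzyl chloride 4 by Suzuki–Miyaura coupling (Pd(dppf)Cl2, K3PO4, toluene/H2O, 80 °C), where oxidative addition now occurs at the easy benzylic C–Cl bond. The fallback comes back to the route at 6.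

Step 4 (Heck reaction on a styrene flanked by two benzyl groups; risk of low conversion). The fallback replaces the Heck/hydrogenation sequence by a B-alkyl Suzuki coupling that makes the saturated bridge directly. It sets out from 6, which is hydroborated anti-Markovnikov with 9-BBN (THF, rt to 60 °C) to give 9-{2-[3-(benzyloxy)-2,6-bis(4-(benzyloxy)benzyl)phenyl]ethyl}-9-borabicyclo[3.3.1]nonane F2. Without isolation F2 is coupled with bromophenol 7 (Pd(dppf)Cl2, aq. K3PO4, THF/DMF, 65 °C) to give 3-{2-[3-(benzyloxy)-2,6-bis(4-(benzyloxy)benzyl)phenyl]ethyl}-5-methoxyphenol F3. Hydrogenolysis of the three benzyl ethers of F3 (H2, Pd/C, EtOAc/MeOH) brings the fallback back to the route at 9, bypassing 8.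

Step 5 (global hydrogenation; risk of incomplete debenzylation from catalyst poisoning, or of partial ring reduction on forcing). The fallback separates deprotection from alkene reduction and uses no heterogeneous metal. It sets out from 8, whose benzyl ethers are cleaved with BCl3 and pentamethylbenzene as cation scavenger (CH2Cl2, −78 °C; the aryl methyl ether survives) to give 2,4-bis(4-hydroxybenzyl)-3-[(E)-2-(3-hydroxy-5-methoxyphenyl)ethenyl]phenol F4. The stilbene double bond of F4 is then saturated with diimide generated from TsNHNH2 and NaOAc (THF/H2O, reflux). The fallback comes back to the route at 9.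

**Further compounds**
F1 | step 3 | 2,2'-[4-(benzyloxy)-2-ethenyl-1,3-phenylene]bis(4,4,5,5-tetramethyl-1,3,2-dioxaborolane) | C=Cc1c(B2OC(C)(C)C(C)(C)O2)c(OCc2ccccc2)ccc1B1OC(C)(C)C(C)(C)O1
F2 | step 4 | 9-{2-[3-(benzyloxy)-2,6-bis(4-(benzyloxy)benzyl)phenyl]ethyl}-9-borabicyclo[3.3.1]nonane | c1ccccc1COc1ccc(Cc2ccc(OCc3ccccc3)cc2)c(CCB2C3CCCC2CCC3)c1Cc1ccc(OCc2ccccc2)cc1
F3 | step 4 | 3-{2-[3-(benzyloxy)-2,6-bis(4-(benzyloxy)benzyl)phenyl]ethyl}-5-methoxyphenol | COc1cc(O)cc(CCc2c(Cc3ccc(OCc4ccccc4)cc3)ccc(OCc3ccccc3)c2Cc2ccc(OCc3ccccc3)cc2)c1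
F4 | step 5 | 2,4-bis(4-hydroxybenzyl)-3-[(E)-2-(3-hydroxy-5-methoxyphenyl)ethenyl]phenol | COc1cc(O)cc(/C=C/c2c(Cc3ccc(O)cc3)ccc(O)c2Cc2ccc(O)cc2)c1
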